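**Assumptions (one line):** 4-hydroxybutan-2-one, cyclopropyl methyl ketone, (R)-3-methylcyclohexanone and tetronic acid (drawn as 4-hydroxyfuran-2(5H)-one) are commercial; the (R) ketone is chosen so that C5 of the product is (R).

## Retrosynthetic overview
1. Target ⇐ Babler–Dauben oxidative transposition of tertiary allylic alcohol **18**. The enone unsaturation is made last, and the cyclohexane ring is never constructed because it comes from (R)-3-methylcyclohexanone.
2. **18** ⇐ key radical step: a silyl-radical-generated primary homoallylic radical from bromide **15** adds to 4-bromobutenolide **17** (addition–elimination). The butenolide ring comes intact from tetronic acid.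
3. **15** ⇐ (R)-5-methylcyclohexenone **12**, by two enolate alkylations (chain first, then MeI, both anti to the C5 methyl) and MeLi addition. This sets C4 and C5.
4. The E,E-chain iodide **9** ⇐ two Julia–Johnson cyclopropylcarbinol openings starting from **1** and **5**.

## Route

**Step 1**
Reactants: **1** 4-hydroxybutan-2-one
Product: **2** 4-(TBDPSO)butan-2-one
Conditions: TBDPSCl, imidazole, DMF, 0 → 25 °C
Reagents that add atoms: TBDPSCl, CC(C)(C)[Si](Cl)(c1ccccc1)c1ccccc1
Why: Silylation of the primary alcohol gives a protected ketone that is inert to Grignard reagents and to HBr.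

**Step 2**
Reactants: **2**
Product: **3** 2-cyclopropyl-4-(TBDPSO)butan-2-ol
Conditions: cyclopropylmagnesium bromide, CeCl3, THF, –78 → 0 °C
Reagents that add atoms: cyclopropylmagnesium bromide, Br[Mg]C1CC1
Why: Organocerium 1,2-addition to the methyl ketone gives the tertiary cyclopropylcarbinol, and CeCl3 suppresses enolisation and β-elimination of the silyl ether.

**Step 3**
Reactants: **3**
Product: **4** (E)-6-bromo-3-methylhex-3-en-1-yl TBDPS ether
Conditions: 48% aq. HBr, ZnBr2, CH2Cl2, 0 °C, short reaction time
Reagents that add atoms: HBr, Br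
Why: Julia–Johnson cyclopropylcarbinyl-cation opening by bromide gives the homoallylic bromide, and the chair-like opening sets the trisubstituted alkene E (typically ≥9:1).

**Step 4**
Reactants: **4** and **5** cyclopropyl methyl ketone
Product: **6** (E)-1-cyclopropyl-1,5-dimethyl-7-(TBDPSO)hept-4-en-1-ol
Conditions: Mg, THF, 40 °C to form the Grignard reagent; then **5**, –20 °C
Reagents that add atoms: none
Why: The homoallylic Grignard reagent adds 1,2 to the cyclopropyl ketone, which builds the second Julia–Johnson precursor.

**Step 5**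
Reactants: **6**
Product: **7** TBDPS ether of (3E,7E)-10-bromo-3,7-dimethyldeca-3,7-dien-1-ol
Conditions: 48% aq. HBr, ZnBr2, CH2Cl2, 0 °C
Reagents that add atoms: HBr, Br
Why: Second Julia–Johnson opening, E-selective as in step 3; the E,E isomer is purified on AgNO3-silica if needed.

**Step 6**
Reactants: **7**
Product: **8** (3E,7E)-10-bromo-3,7-dimethyldeca-3,7-dien-1-ol
Conditions: HF·pyridine, THF/pyridine, 0 °C
Reagents that add atoms: none
Why: Fluoride cleaves the silyl ether and leaves the alkyl bromide and the alkenes untouched.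

**Step 7**
Reactants: **8**
Product: **9** (3E,7E)-10-bromo-1-iodo-3,7-dimethyldeca-3,7-diene
Conditions: PPh3, I2, imidazole, Et2O/MeCN, 0 °C
Reagents that add atoms: iodine, II
Why: Appel-type conversion of the primary alcohol to the iodide, which is the more reactive electrophile for the later enolate alkylation.

**Step 8**
Reactants: **10** (R)-3-methylcyclohexanone
Product: **11** (R)-trimethyl[(5-methylcyclohex-1-en-1-yl)oxy]silane
Conditions: LDA, TMSCl, THF, –78 °C
Reagents that add atoms: TMSCl, C[Si](C)(C)Cl
Why: Kinetic deprotonation at the less hindered C6 gives the silyl enol ether that leads to the 5-methylcyclohex-2-enone regiochemistry. The C2-enol regioisomer is a minor product removed by chromatography.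

**Step 9**
Reactants: **11**
Product: **12** (R)-5-methylcyclohex-2-en-1-one
Conditions: Pd(OAc)2, MeCN, 25 °C
Reagents that add atoms: none
Why: Saegusa–Ito oxidation of the silyl enol ether introduces the C=C bond away from the methyl-bearing carbon, and the (R) centre is untouched.

**Step 10**
Reactants: **12** and **9**
Product: **13** (5R)-6-[(3E,7E)-10-bromo-3,7-dimethyldeca-3,7-dien-1-yl]-5-methylcyclohex-2-en-1-one (C6 trans to the C5 methyl, major)
Conditions: LDA, THF, –78 °C; then **9**, DMPU, –78 → –20 °C
Reagents that add atoms: none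
Why: The kinetic cross-conjugated α′-enolate is alkylated by the more reactive iodide (the bromide is untouched), with the electrophile approaching anti to the C5 methyl. Stereochemistry at this carbon is erased in the next step.

**Step 11**
Reactants: **13**
Product: **14** (5R,6R)-6-[(3E,7E)-10-bromo-3,7-dimethyldeca-3,7-dien-1-yl]-5,6-dimethylcyclohex-2-en-1-one
Conditions: LDA, THF, –78 → 0 °C, HMPA; then MeI, –78 → 0 °C
Reagents that add atoms: MeI, CI
Why: Re-enolisation gives a planar dienolate with the C5 methyl pseudo-axial (A1,2 strain), so methylation occurs anti to it. This sets the quaternary centre with the methyl trans and the chain cis to the C5 methyl, i.e. the (4R,5R) relationship of the target.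

**Step 12**
Reactants: **14**
Product: **15** (5R,6R)-6-[(3E,7E)-10-bromo-3,7-dimethyldeca-3,7-dien-1-yl]-1,5,6-trimethylcyclohex-2-en-1-ol (C1 epimers)
Conditions: MeLi, CeCl3, THF, –78 °C
Reagents that add atoms: methyllithium, C[Li]
Why: Organocerium 1,2-addition to the hindered enone has no enolisable α-H (C6 is quaternary and C2 is sp2); the new carbinol stereocentre is destroyed in step 15.

**Step 13**
Reactants: **16** tetronic acid
Product: **17** 4-bromofuran-2(5H)-one
Conditions: (COBr)2, DMF (cat.), CH2Cl2, 0 → 25 °C
Reagents that add atoms: oxalyl bromide, BrC(=O)C(=O)Br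
Why: Vinylogous acid-to-bromide conversion gives a β-bromobutenolide that is a good radical acceptor.

**Step 14**
Reactants: **15** and **17**
Product: **18** (5R,6R)-6-{(3E,7E)-3,7-dimethyl-10-(5-oxo-2,5-dihydrofuran-3-yl)deca-3,7-dien-1-yl}-1,5,6-trimethylcyclohex-2-en-1-ol
Conditions: (TMS)3SiH (1.5 equiv, syringe pump), Et3B/air (cat.), **17** (3 equiv), 2,6-lutidine, PhCF3, 25 °C
Reagents that add atoms: none (the silane and Br leave as (TMS)3SiBr and lutidinium HBr)
Why: Proposed new method: (TMS)3Si• abstracts Br selectively from the primary alkyl bromide to give a primary homoallylic radical, which adds to C4 of the bromobutenolide to give an α-carbonyl radical. That radical either loses Br• by β-scission or is reduced and then dehydrobrominated by the lutidine, restoring the C3=C4 butenolide. The closest known chemistry is Giese addition–elimination onto β-halo or β-sulfonyl enoates.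

**Step 15**
Reactants: **18**
Product: **19** cyclolinteinone, (4R,5R)-3,4,5-trimethyl-4-[(3E,7E)-3,7-dimethyl-10-(5-oxo-2,5-dihydrofuran-3-yl)deca-3,7-dien-1-yl]cyclohex-2-en-1-one
Conditions: PCC, NaOAc, Celite, CH2Cl2, 25 °C
Reagents that add atoms: none
Why: Babler–Dauben oxidative 1,3-transposition of the tertiary allylic alcohol (via the chromate ester and [3,3] shift) moves the oxygen to old C3 and places the methyl on the new β-carbon. The C4 and C5 stereocentres and the E,E-alkenes are not involved.

## Compound list
1 | 4-hydroxybutan-2-one | CC(=O)CCO | starting material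
2 | 4-(TBDPSO)butan-2-one | CC(=O)CCO[Si](c1ccccc1)(c1ccccc1)C(C)(C)C | intermediate
3 | 2-cyclopropyl-4-(TBDPSO)butan-2-ol | CC(O)(C1CC1)CCO[Si](c1ccccc1)(c1ccccc1)C(C)(C)C | intermediate
4 | (E)-6-bromo-3-methylhex-3-en-1-yl TBDPS ether | CC(C)(C)[Si](c1ccccc1)(c1ccccc1)OCC/C(C)=C/CCBr | intermediate
5 | cyclopropyl methyl ketone | CC(=O)C1CC1 | starting material
6 | (E)-1-cyclopropyl-1,5-dimethyl-7-(TBDPSO)hept-4-en-1-ol | CC(C)(C)[Si](c1ccccc1)(c1ccccc1)OCC/C(C)=C/CCC(C)(O)C1CC1 | intermediate
7 | TBDPS ether of (3E,7E)-10-bromo-3,7-dimethyldeca-3,7-dien-1-ol | CC(C)(C)[Si](c1ccccc1)(c1ccccc1)OCC/C(C)=C/CC/C(C)=C/CCBr | intermediate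
8 | (3E,7E)-10-bromo-3,7-dimethyldeca-3,7-dien-1-ol | OCC/C(C)=C/CC/C(C)=C/CCBr | intermediate
9 | (3E,7E)-10-bromo-1-iodo-3,7-dimethyldeca-3,7-diene | ICC/C(C)=C/CC/C(C)=C/CCBr | intermediate
10 | (R)-3-methylcyclohexanone | O=C1CCC[C@@H](C)C1 | starting material
11 | (R)-trimethyl[(5-methylcyclohex-1-en-1-yl)oxy]silane | C[Si](C)(C)OC1=CCC[C@@H](C)C1 | intermediate
12 | (R)-5-methylcyclohex-2-en-1-one | O=C1C=CC[C@@H](C)C1 | intermediate
13 | (5R)-6-[(3E,7E)-10-bromo-3,7-dimethyldeca-3,7-dien-1-yl]-5-methylcyclohex-2-en-1-one (C6 epimeric) | O=C1C=CC[C@@H](C)C1CC/C(C)=C/CC/C(C)=C/CCBr | intermediate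
14 | (5R,6R)-6-[(3E,7E)-10-bromo-3,7-dimethyldeca-3,7-dien-1-yl]-5,6-dimethylcyclohex-2-en-1-one | O=C1C=CC[C@@H](C)[C@@]1(C)CC/C(C)=C/CC/C(C)=C/CCBr | intermediate
15 | tertiary allylic alcohol (C1 epimers) | CC1(O)C=CC[C@@H](C)[C@@]1(C)CC/C(C)=C/CC/C(C)=C/CCBr | intermediate
16 | tetronic acid (4-hydroxyfuran-2(5H)-one) | OC1=CC(=O)OC1 | starting material
17 | 4-bromofuran-2(5H)-one | BrC1=CC(=O)OC1 | intermediate
18 | butenolide-bearing tertiary allylic alcohol (C1 epimers) | CC1(O)C=CC[C@@H](C)[C@@]1(C)CC/C(C)=C/CC/C(C)=C/CCC1=CC(=O)OC1 | intermediate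
19 | cyclolinteinone | CC1=CC(=O)C[C@@H](C)[C@@]1(C)CC/C(C)=C/CC/C(C)=C/CCC1=CC(=O)OC1 | target

## Totals
- Total steps: 15.
- Longest linear sequence: 12 steps (1→2→3→4→6→7→8→9→13→14→15→18→19).

## Three steps most likely to fail
1. **Step 14 (radical coupling with 4-bromobutenolide).** Risks are polymerisation or reduction of the acceptor and competing silyl-radical addition to alkenes. Fallback: convert bromide **15** to the alkylzinc (Zn, LiCl) and couple with **17** by Pd-catalysed Negishi coupling, a polar organometallic route.
2. **Step 11 (quaternisation diastereoselectivity).** The anti-methylation of a crowded dienolate may give a poor dr, and the epimer cannot be equilibrated.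
3. **Step 15 (Babler–Dauben on a tertiary alcohol next to a quaternary carbon, with the polyene and butenolide present).** Fallback: dehydrate **18** (Burgess reagent) to the trisubstituted cyclohexene and install the C1 carbonyl by Pd(OH)2/C–TBHP allylic C–H oxidation of the ring CH2.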